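**Plan** (flavanone numbering; unit 1 is the 4-methoxyphenyl half and unit 2 the 4-hydroxyphenyl half, so C3(1) means C3 of unit 1)
1. Cuts: the two C4 ketones go back to a C4(2) methyl ether and a C4(1) methylene. Ring C of unit 2 is then opened at O1(2)–C2(2) and C3(2)–C4(2), the styrene at its C=C, and ring C of unit 1 at O1(1)–C2(1) and C3(1)–C4(1).
2. Enabling feature: in ring C of unit 2 the two cut bonds flank the trans C2(2)–C3(2) pair, and C2(2) bears a 4-oxygenated aryl group. This is what an (E)-styrene leaves behind after [4+2] addition to an ortho-quinone methide.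
3. Forward: one dibromosalicylaldehyde is used twice. It first closes ring C of unit 1 with 4-methoxycinnamaldehyde and later, after olefination of the C3(1) side chain, serves as methide precursor to close ring C of unit 2. The ketones follow, unit 2 first and unit 1 last.
4. Stereochemistry: C2(1) comes from iminium catalysis and C3(1) (cis) from hydrogenation anti to the 2-aryl group. C2(2)/C3(2) are trans because the alkene is (E), and their sense is set by attack anti to the C2(1) branch.
5. Safeguards: bromine at C6/C8 of both A rings blocks Friedel–Crafts attack by the cationic methide. Unit 1 stays a flavan (C4 = CH2) until the end, so its cis pair cannot ionise, eliminate or epimerise.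

Key step: step 9

Assumption: the sense of induction in step 3 is taken from the accepted shielding model of the (S)-diarylprolinol silyl ether iminium ion (the (R)-catalyst is equally available), and the C4 ether and carbinol centres are drawn as the expected epimers, all of which vanish on oxidation.

Step 1
Reactants: 1 2,4,6-trihydroxybenzaldehyde
Product: 2 4,6-bis(benzyloxy)-2-hydroxybenzaldehyde
Conditions: BnBr (2.05 equiv), K2CO3 (2.1 equiv), DMF, rt
Reagents that add atoms: benzyl bromide BrCc1ccccc1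
Why: Williamson etherification should stop after two benzylations because the last ortho hydroxyl is hydrogen-bonded to the formyl oxygen and is the least nucleophilic.

Step 2
Reactants: 2 4,6-bis(benzyloxy)-2-hydroxybenzaldehyde
Product: 3 4,6-bis(benzyloxy)-3,5-dibromo-2-hydroxybenzaldehyde
Conditions: NBS (2.1 equiv), CH2Cl2, 0 °C, dark
Reagents that add atoms: N-bromosuccinimide O=C1CCC(=O)N1Br
Why: Electrophilic aromatic bromination fills the only two free, oxygen-activated ring positions, which later denies every A ring a site for Friedel–Crafts alkylation and makes the derived methide more electrophilic.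

Step 3
Reactants: 3 4,6-bis(benzyloxy)-3,5-dibromo-2-hydroxybenzaldehyde; 4 (E)-4-methoxycinnamaldehyde
Product: 5 (R)-5,7-bis(benzyloxy)-6,8-dibromo-2-(4-methoxyphenyl)-2H-chromene-3-carbaldehyde
Conditions: (S)-2-[diphenyl(trimethylsilyloxy)methyl]pyrrolidine (20 mol %), 2-nitrobenzoic acid (20 mol %), 4 Å MS, toluene, rt
Reagents that add atoms: none
Why: The domino oxa-Michael/aldol condensation under iminium–enamine catalysis closes ring C of unit 1, with the phenol adding to the iminium face not shielded by the diphenyl(silyloxy)methyl group to set C2(1), and the bromine-rich product can be recrystallised to raise its enantiopurity.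

Step 4
Reactants: 5 (R)-5,7-bis(benzyloxy)-6,8-dibromo-2-(4-methoxyphenyl)-2H-chromene-3-carbaldehyde
Product: 6 (R)-[5,7-bis(benzyloxy)-6,8-dibromo-2-(4-methoxyphenyl)-2H-chromen-3-yl]methanol
Conditions: NaBH4, CeCl3·7H2O, MeOH/THF, 0 °C
Reagents that add atoms: none
Why: Luche reduction gives 1,2-reduction of the enal and leaves the C3=C4 bond, the aryl bromides and C2(1) untouched.

Step 5
Reactants: 6 (R)-[5,7-bis(benzyloxy)-6,8-dibromo-2-(4-methoxyphenyl)-2H-chromen-3-yl]methanol
Product: 7 [(2S,3S)-5,7-bis(benzyloxy)-6,8-dibromo-2-(4-methoxyphenyl)chroman-3-yl]methanol (2,3-cis)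
Conditions: H2 (1 atm), [Ir(cod)(PCy3)(py)]PF6 (5 mol %), CH2Cl2, rt
Reagents that add atoms: none
Why: Homogeneous hydroxyl-assisted hydrogenation spares aryl bromides and benzyl ethers, and because allylic strain with the C3 substituent holds the 2-aryl group pseudoaxial, hydrogen is delivered to the opposite face so that C3(1) emerges cis to C2(1).

Step 6
Reactants: 7 [(2S,3S)-5,7-bis(benzyloxy)-6,8-dibromo-2-(4-methoxyphenyl)chroman-3-yl]methanol
Product: 8 5-{[(2S,3R)-5,7-bis(benzyloxy)-6,8-dibromo-2-(4-methoxyphenyl)chroman-3-yl]methylsulfanyl}-1-phenyl-1H-tetrazole (2,3-cis)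
Conditions: 1-phenyl-1H-tetrazole-5-thiol, PPh3, DIAD, THF, 0 °C to rt
Reagents that add atoms: 1-phenyl-1H-tetrazole-5-thiol Sc1nnnn1-c1ccccc1
Why: Mitsunobu thioetherification of the primary alcohol occurs at the exocyclic CH2 and touches no stereocentre (the descriptor at C3 changes only through priorities).

Step 7
Reactants: 8 5-{[(2S,3R)-5,7-bis(benzyloxy)-6,8-dibromo-2-(4-methoxyphenyl)chroman-3-yl]methylsulfanyl}-1-phenyl-1H-tetrazole
Product: 9 5-{[(2S,3R)-5,7-bis(benzyloxy)-6,8-dibromo-2-(4-methoxyphenyl)chroman-3-yl]methylsulfonyl}-1-phenyl-1H-tetrazole (2,3-cis)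
Conditions: 30% H2O2, (NH4)6Mo7O24·4H2O (15 mol %), EtOH/THF, 0 °C to rt
Reagents that add atoms: hydrogen peroxide OO
Why: Molybdate-catalysed sulfide-to-sulfone oxidation is chemoselective for sulfur in the presence of benzyl ethers and fully substituted arenes.

Step 8
Reactants: 9 5-{[(2S,3R)-5,7-bis(benzyloxy)-6,8-dibromo-2-(4-methoxyphenyl)chroman-3-yl]methylsulfonyl}-1-phenyl-1H-tetrazole; 10 4-benzyloxybenzaldehyde
Product: 11 (2S,3S)-5,7-bis(benzyloxy)-3-[(E)-2-(4-benzyloxyphenyl)ethenyl]-6,8-dibromo-2-(4-methoxyphenyl)chroman (2,3-cis)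
Conditions: KHMDS (1.1 equiv), DME, −78 °C; then 10, −78 °C to rt
Reagents that add atoms: none
Why: Julia–Kocienski olefination of an alkyl phenyltetrazolyl sulfone with an aromatic aldehyde is reliably (E)-selective, and placing the carbanion on the exocyclic CH2 rather than passing through a C3(1) aldehyde keeps the cis centre away from any enolisable position.

Step 9
Reactants: 11 (2S,3S)-5,7-bis(benzyloxy)-3-[(E)-2-(4-benzyloxyphenyl)ethenyl]-6,8-dibromo-2-(4-methoxyphenyl)chroman; 3 4,6-bis(benzyloxy)-3,5-dibromo-2-hydroxybenzaldehyde; 12 trimethyl orthoformate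
Product: 15 (2R,3R,4R)-5,7-bis(benzyloxy)-2-(4-benzyloxyphenyl)-3-[(2S,3S)-5,7-bis(benzyloxy)-6,8-dibromo-2-(4-methoxyphenyl)chroman-3-yl]-6,8-dibromo-4-methoxychroman, via dimethyl acetal 13 (not isolated), via methoxy ortho-quinone methide cation 14 (not isolated)
Conditions: 3 (2 equiv), HC(OMe)3 (4 equiv), Sc(OTf)3 (10 mol %), CH2Cl2, −20 °C to rt
Reagents that add atoms: trimethyl orthoformate (12) COC(OC)OC
Why: Sc(OTf)3 turns 3 and 12 into acetal 13, which loses methanol to give 14, the O-protonated 4-methoxy ortho-quinone methide, and this electron-poor 1-oxadiene adds to the electron-rich (E)-styrene of 11 in an inverse-demand hetero-Diels–Alder reaction that is either concerted and strongly asynchronous or stepwise through the 4-benzyloxybenzyl cation. The closest known reaction type is the acid-promoted three-component union of salicylaldehydes, orthoformates and styrenes to 4-alkoxy-2-arylchromans. Ring C of unit 2 closes by intermolecular [4+2] cycloaddition, C3(2)–C4(2) forming ahead of O1(2)–C2(2), and the 4-benzyloxyphenyl group fixes the regiochemistry by carrying the developing charge at C2(2). The trans C2(2)/C3(2) relation is inherited from the (E)-alkene and is also the diequatorial result of a stepwise closure, whereas C4(2) should come out 2,4-cis from the endo mode and is erased in step 12. The sense of C3(2) and C2(2) relative to C3(1) depends on the allylic centre: the styryl group sits axial on the cis-flavan half-chair with C3(1)–H eclipsing the alkene, so one face lies against the C2(1) branch and its 4-methoxyphenyl group and the other against the bare C4(1) methylene, and attack from the C4(1) side gives the configuration drawn. The step needs the methide to choose the alkene over arene carbons and needs unit 1 to survive the acid, which the four bromine atoms (no free A-ring position) and the C4(1) methylene (nothing to ionise or eliminate) secure.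

Step 10
Reactants: 15 (2R,3R,4R)-5,7-bis(benzyloxy)-2-(4-benzyloxyphenyl)-3-[(2S,3S)-5,7-bis(benzyloxy)-6,8-dibromo-2-(4-methoxyphenyl)chroman-3-yl]-6,8-dibromo-4-methoxychroman
Product: 16 (2R,3R,4R)-5,7-bis(benzyloxy)-2-(4-benzyloxyphenyl)-3-[(2S,3S)-5,7-bis(benzyloxy)-2-(4-methoxyphenyl)chroman-3-yl]-4-methoxychroman
Conditions: n-BuLi (6 equiv), THF, −78 °C; then H2O
Reagents that add atoms: none
Why: Fourfold bromine–lithium exchange, assisted by the flanking alkoxy groups, followed by protonation removes the caps at low temperature without touching benzyl ethers, the methyl ether or any stereocentre.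

Step 11
Reactants: 16 (2R,3R,4R)-5,7-bis(benzyloxy)-2-(4-benzyloxyphenyl)-3-[(2S,3S)-5,7-bis(benzyloxy)-2-(4-methoxyphenyl)chroman-3-yl]-4-methoxychroman
Product: 17 (2R,3R,4R)-5,7-bis(benzyloxy)-2-(4-benzyloxyphenyl)-3-[(2S,3S)-5,7-bis(benzyloxy)-2-(4-methoxyphenyl)chroman-3-yl]chroman-4-ol
Conditions: TsOH·H2O (10 mol %), THF/H2O 4:1, 0 °C to rt
Reagents that add atoms: water O
Why: In this SN1 solvolysis the C4(2) ether on the uncapped 5,7-dibenzyloxy ring ionises under mild acid and the cation is taken up by the large excess of water anti to the C3(2) substituent, while unit 1, still lacking any C4 oxygen, can neither ionise nor close a cyclic ether onto C4(2).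

Step 12
Reactants: 17 (2R,3R,4R)-5,7-bis(benzyloxy)-2-(4-benzyloxyphenyl)-3-[(2S,3S)-5,7-bis(benzyloxy)-2-(4-methoxyphenyl)chroman-3-yl]chroman-4-ol
Product: 18 (2R,3S)-5,7-bis(benzyloxy)-2-(4-benzyloxyphenyl)-3-[(2S,3S)-5,7-bis(benzyloxy)-2-(4-methoxyphenyl)chroman-3-yl]chroman-4-one
Conditions: Dess–Martin periodinane (1.5 equiv), NaHCO3, CH2Cl2, 0 °C to rt
Reagents that add atoms: none
Why: Buffered Dess–Martin oxidation converts the acid-labile benzylic carbinol into the unit 2 flavanone, whose trans C2(2)/C3(2) pair is the preferred arrangement and whose carbonyl group deactivates ring A of unit 2 for the next step.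

Step 13
Reactants: 18 (2R,3S)-5,7-bis(benzyloxy)-2-(4-benzyloxyphenyl)-3-[(2S,3S)-5,7-bis(benzyloxy)-2-(4-methoxyphenyl)chroman-3-yl]chroman-4-one
Product: 19 (2R,3S)-5,7-bis(benzyloxy)-2-(4-benzyloxyphenyl)-3-[(2S,3R,4R)-5,7-bis(benzyloxy)-4-hydroxy-2-(4-methoxyphenyl)chroman-3-yl]chroman-4-one
Conditions: DDQ (1.5 equiv), CH2Cl2/H2O 10:1, 0 °C to rt
Reagents that add atoms: water O
Why: Benzylic C–H oxidation by hydride abstraction, known for C4 of 5,7-dibenzyloxyflavans, should strike only the one remaining electron-rich A ring by removing the pseudoaxial C4(1)–H anti to the axial C3(1) substituent, after which water enters from that open face, the equatorial C3(1)–H is misaligned for elimination, and any over-oxidation merely gives the product of step 14.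

Step 14
Reactants: 19 (2R,3S)-5,7-bis(benzyloxy)-2-(4-benzyloxyphenyl)-3-[(2S,3R,4R)-5,7-bis(benzyloxy)-4-hydroxy-2-(4-methoxyphenyl)chroman-3-yl]chroman-4-one
Product: 20 (2S,3S)-5,7-bis(benzyloxy)-3-[(2R,3S)-5,7-bis(benzyloxy)-2-(4-benzyloxyphenyl)-4-oxochroman-3-yl]-2-(4-methoxyphenyl)chroman-4-one
Conditions: Dess–Martin periodinane (1.5 equiv), NaHCO3, CH2Cl2, 0 °C
Reagents that add atoms: none
Why: Dess–Martin oxidation works under near-neutral conditions, which matters because the cis C2(1)/C3(1) pair becomes epimerisable only from here on, so soluble base, acid and long contact with silica are avoided.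

Step 15
Reactants: 20 (2S,3S)-5,7-bis(benzyloxy)-3-[(2R,3S)-5,7-bis(benzyloxy)-2-(4-benzyloxyphenyl)-4-oxochroman-3-yl]-2-(4-methoxyphenyl)chroman-4-one
Product: 21 (2S,3S)-3-[(2R,3S)-5,7-dihydroxy-2-(4-hydroxyphenyl)-4-oxochroman-3-yl]-5,7-dihydroxy-2-(4-methoxyphenyl)chroman-4-one (target)
Conditions: H2 (1 atm), 10% Pd/C, EtOAc/MeOH, rt
Reagents that add atoms: none
Why: Catalytic hydrogenolysis removes the five aryl benzyl ethers under neutral conditions that neither enolise the cis flavanone nor normally reduce the electron-rich flavanone carbonyl groups or the C2–O bonds.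

**Compound list**
1 | 2,4,6-trihydroxybenzaldehyde | O=Cc1c(O)cc(O)cc1O | starting material
2 | 4,6-bis(benzyloxy)-2-hydroxybenzaldehyde | O=Cc1c(O)cc(OCc2ccccc2)cc1OCc1ccccc1 | intermediate
3 | 4,6-bis(benzyloxy)-3,5-dibromo-2-hydroxybenzaldehyde | O=Cc1c(O)c(Br)c(OCc2ccccc2)c(Br)c1OCc1ccccc1 | intermediate
4 | (E)-4-methoxycinnamaldehyde | COc1ccc(/C=C/C=O)cc1 | starting material
5 | (R)-chromene-3-carbaldehyde of unit 1 | COc1ccc([C@H]2Oc3c(Br)c(OCc4ccccc4)c(Br)c(OCc4ccccc4)c3C=C2C=O)cc1 | intermediate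
6 | (R)-chromen-3-ylmethanol of unit 1 | COc1ccc([C@H]2Oc3c(Br)c(OCc4ccccc4)c(Br)c(OCc4ccccc4)c3C=C2CO)cc1 | intermediate
7 | (2S,3S)-cis-flavan-3-ylmethanol | COc1ccc([C@H]2Oc3c(Br)c(OCc4ccccc4)c(Br)c(OCc4ccccc4)c3C[C@H]2CO)cc1 | intermediate
8 | (2S,3R)-cis-flavan-3-ylmethyl phenyltetrazolyl sulfide | COc1ccc([C@H]2Oc3c(Br)c(OCc4ccccc4)c(Br)c(OCc4ccccc4)c3C[C@H]2CSc2nnnn2-c2ccccc2)cc1 | intermediate
9 | (2S,3R)-cis-flavan-3-ylmethyl phenyltetrazolyl sulfone | COc1ccc([C@H]2Oc3c(Br)c(OCc4ccccc4)c(Br)c(OCc4ccccc4)c3C[C@H]2CS(=O)(=O)c2nnnn2-c2ccccc2)cc1 | intermediate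
10 | 4-benzyloxybenzaldehyde | O=Cc1ccc(OCc2ccccc2)cc1 | starting material
11 | (2S,3S)-cis-3-[(E)-4-benzyloxystyryl]-6,8-dibromoflavan (key-step precursor) | COc1ccc([C@H]2Oc3c(Br)c(OCc4ccccc4)c(Br)c(OCc4ccccc4)c3C[C@H]2/C=C/c2ccc(OCc3ccccc3)cc2)cc1 | intermediate
12 | trimethyl orthoformate | COC(OC)OC | starting material
13 | 3,5-bis(benzyloxy)-2,4-dibromo-6-(dimethoxymethyl)phenol | COC(OC)c1c(O)c(Br)c(OCc2ccccc2)c(Br)c1OCc1ccccc1 | intermediate (not isolated)
14 | O-protonated 4-methoxy ortho-quinone methide (aryl methoxycarbenium ion) | C[O+]=Cc1c(O)c(Br)c(OCc2ccccc2)c(Br)c1OCc1ccccc1 | intermediate (not isolated)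
15 | tetrabromo penta-O-benzyl biflavan, unit 2 as 4-methyl ether (key-step product) | COc1ccc([C@H]2Oc3c(Br)c(OCc4ccccc4)c(Br)c(OCc4ccccc4)c3C[C@H]2[C@@H]2[C@@H](OC)c3c(OCc4ccccc4)c(Br)c(OCc4ccccc4)c(Br)c3O[C@H]2c2ccc(OCc3ccccc3)cc2)cc1 | intermediate
16 | uncapped penta-O-benzyl biflavan 4(2)-methyl ether | COc1ccc([C@H]2Oc3cc(OCc4ccccc4)cc(OCc4ccccc4)c3C[C@H]2[C@@H]2[C@@H](OC)c3c(OCc4ccccc4)cc(OCc4ccccc4)cc3O[C@H]2c2ccc(OCc3ccccc3)cc2)cc1 | intermediate
17 | biflavan 4(2)-ol | COc1ccc([C@H]2Oc3cc(OCc4ccccc4)cc(OCc4ccccc4)c3C[C@H]2[C@@H]2[C@@H](O)c3c(OCc4ccccc4)cc(OCc4ccccc4)cc3O[C@H]2c2ccc(OCc3ccccc3)cc2)cc1 | intermediate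
18 | flavan(1)–flavanone(2) | COc1ccc([C@H]2Oc3cc(OCc4ccccc4)cc(OCc4ccccc4)c3C[C@H]2[C@@H]2C(=O)c3c(OCc4ccccc4)cc(OCc4ccccc4)cc3O[C@H]2c2ccc(OCc3ccccc3)cc2)cc1 | intermediate
19 | flavan-4-ol(1)–flavanone(2) | COc1ccc([C@H]2Oc3cc(OCc4ccccc4)cc(OCc4ccccc4)c3[C@H](O)[C@H]2[C@@H]2C(=O)c3c(OCc4ccccc4)cc(OCc4ccccc4)cc3O[C@H]2c2ccc(OCc3ccccc3)cc2)cc1 | intermediate
20 | penta-O-benzyl biflavanone | COc1ccc([C@H]2Oc3cc(OCc4ccccc4)cc(OCc4ccccc4)c3C(=O)[C@H]2[C@@H]2C(=O)c3c(OCc4ccccc4)cc(OCc4ccccc4)cc3O[C@H]2c2ccc(OCc3ccccc3)cc2)cc1 | intermediate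
21 | CNP0196568.4 | COc1ccc([C@H]2Oc3cc(O)cc(O)c3C(=O)[C@H]2[C@@H]2C(=O)c3c(O)cc(O)cc3O[C@H]2c2ccc(O)cc2)cc1 | target

Total step count: 15. Longest linear sequence: 15 steps (1 to 21).

**Steps most likely to fail**

Step 9. An (E)-alkene exerts little allylic strain, so discrimination between the two alkene faces may be poor. Addition to the branched alkene may also be slow.
- The fallback replaces kinetic face control by equilibration and sets out from 11.
- The cycloaddition is run as before, and 15 is carried on together with the unit 2 face isomer of the cycloadduct F1 [(2S,3S,4S) in unit 2].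
- Bromine–lithium exchange and protonation give the uncapped face isomer F2.
- Aqueous acid gives the face-isomeric 4(2)-carbinol F3, and buffered Dess–Martin oxidation gives the (2S,3R)-unit 2 flavanone diastereomer F4.
- At this stage unit 1 is a plain flavan with no acidic C–H. The unit 2 flavanone, in contrast, opens reversibly with NaOAc in hot EtOH by retro-oxa-Michael reaction to the alpha-substituted 2'-hydroxychalcone F5, which erases C2(2) and C3(2).
- Reclosure returns the two trans flavanones. Compound 18 is separated and F4 is resubmitted, so the fallback comes back to the route at 18.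

Step 11. The axial C3(2) proton may be lost from the C4(2) cation, so that elimination to a flav-3-ene competes with capture by water.
- The fallback avoids the cation altogether and sets out from 11 and 3.
- The cycloaddition is run with triallyl orthoformate in place of 12 and gives the tetrabromo 4(2)-allyl ether F6.
- Bromine–lithium exchange and protonation at −78 °C give the uncapped 4(2)-allyl ether F7.
- The allyl group is removed by nickel-catalysed hydroalumination–elimination (DIBAL-H, NiCl2(dppp), toluene, 0 °C) under non-acidic conditions, which comes back to the route at 17.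

Step 3. The aldol closure onto the crowded, oxygen-rich formyl group may be slow with the bulky catalyst. The reversible oxa-Michael step would then erode the enantiomeric purity.
- The fallback gives up asymmetric catalysis for resolution and sets out from 3 and 4.
- Pyrrolidine and benzoic acid in toluene give the racemic chromene aldehyde F8, and Luche reduction gives the racemic chromenylmethanol F9.
- Esterification with (S)-2-methoxy-2-phenylacetic acid (DCC, DMAP) gives the (R)-alcohol (S)-O-methylmandelate F10 and the (S)-alcohol (S)-O-methylmandelate F11. These are separated by crystallisation or chromatography.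
- Methanolysis of F10 (K2CO3, MeOH) comes back to the route at 6.

**Further compounds**
F1 | step 9 | unit 2 face isomer of the cycloadduct, (2S,3S,4S) in unit 2 | COc1ccc([C@H]2Oc3c(Br)c(OCc4ccccc4)c(Br)c(OCc4ccccc4)c3C[C@H]2[C@H]2[C@H](OC)c3c(OCc4ccccc4)c(Br)c(OCc4ccccc4)c(Br)c3O[C@@H]2c2ccc(OCc3ccccc3)cc2)cc1
F2 | step 9 | uncapped face isomer | COc1ccc([C@H]2Oc3cc(OCc4ccccc4)cc(OCc4ccccc4)c3C[C@H]2[C@H]2[C@H](OC)c3c(OCc4ccccc4)cc(OCc4ccccc4)cc3O[C@@H]2c2ccc(OCc3ccccc3)cc2)cc1
F3 | step 9 | face-isomeric 4(2)-carbinol | COc1ccc([C@H]2Oc3cc(OCc4ccccc4)cc(OCc4ccccc4)c3C[C@H]2[C@H]2[C@H](O)c3c(OCc4ccccc4)cc(OCc4ccccc4)cc3O[C@@H]2c2ccc(OCc3ccccc3)cc2)cc1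
F4 | step 9 | (2S,3R)-unit 2 flavanone diastereomer | COc1ccc([C@H]2Oc3cc(OCc4ccccc4)cc(OCc4ccccc4)c3C[C@H]2[C@H]2C(=O)c3c(OCc4ccccc4)cc(OCc4ccccc4)cc3O[C@@H]2c2ccc(OCc3ccccc3)cc2)cc1
F5 | step 9 | alpha-substituted 2'-hydroxychalcone (alkene geometry not fixed) | COc1ccc([C@H]2Oc3cc(OCc4ccccc4)cc(OCc4ccccc4)c3C[C@H]2C(=Cc2ccc(OCc3ccccc3)cc2)C(=O)c2c(O)cc(OCc3ccccc3)cc2OCc2ccccc2)cc1
F6 | step 11 | tetrabromo 4(2)-allyl ether | COc1ccc([C@H]2Oc3c(Br)c(OCc4ccccc4)c(Br)c(OCc4ccccc4)c3C[C@H]2[C@@H]2[C@@H](OCC=C)c3c(OCc4ccccc4)c(Br)c(OCc4ccccc4)c(Br)c3O[C@H]2c2ccc(OCc3ccccc3)cc2)cc1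
F7 | step 11 | uncapped 4(2)-allyl ether | COc1ccc([C@H]2Oc3cc(OCc4ccccc4)cc(OCc4ccccc4)c3C[C@H]2[C@@H]2[C@@H](OCC=C)c3c(OCc4ccccc4)cc(OCc4ccccc4)cc3O[C@H]2c2ccc(OCc3ccccc3)cc2)cc1
F8 | step 3 | racemic chromene aldehyde | COc1ccc(C2Oc3c(Br)c(OCc4ccccc4)c(Br)c(OCc4ccccc4)c3C=C2C=O)cc1
F9 | step 3 | racemic chromenylmethanol | COc1ccc(C2Oc3c(Br)c(OCc4ccccc4)c(Br)c(OCc4ccccc4)c3C=C2CO)cc1
F10 | step 3 | (R)-alcohol (S)-O-methylmandelate | COc1ccc([C@H]2Oc3c(Br)c(OCc4ccccc4)c(Br)c(OCc4ccccc4)c3C=C2COC(=O)[C@@H](OC)c2ccccc2)cc1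
F11 | step 3 | (S)-alcohol (S)-O-methylmandelate | COc1ccc([C@@H]2Oc3c(Br)c(OCc4ccccc4)c(Br)c(OCc4ccccc4)c3C=C2COC(=O)[C@@H](OC)c2ccccc2)cc1
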